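**Strategy.** The route rests on disconnecting the aryl ether bond O1–C8a of ring C, so that C2 is fixed as a free (S)-carbinol before the pyranone ring exists. The key step, a palladium-catalysed intramolecular C–O coupling, closes ring C in one operation and carries the C2 configuration over unchanged. It exploits that C8a of ring A lies ortho to the C4 acyl group on C4a and bears one of the two equivalent chelated hydroxyls of phloroacetophenone, which is turned into a triflate. The precursor is an open-chain β-hydroxy ketone, made by a catalytic enantioselective Mukaiyama aldol reaction, with a C8a triflate and silyl ethers at O5 and O7.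

Key step: step 6

Flavanone numbering (O1, C2, C3, C4, C4a, C5–C8, C8a; ring A = benzo ring, ring B = 2-aryl ring, ring C = pyranone) is used for the open-chain precursors as well; "geranyl" = (2E)-3,7-dimethylocta-2,6-dien-1-yl.

Assumption: the (S,S)-bis-phosphoramide of step 5 is chosen on the accepted facial model of this catalyst class (enol silane adds to the Si face of an aromatic aldehyde); should the sense prove opposite, the (R,R)-catalyst is used with no other change.

**Step 1**
Reactants: 1 4-hydroxybenzaldehyde; 2 geranyl bromide [(2E)-1-bromo-3,7-dimethylocta-2,6-diene]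
Product: 3 4-(geranyloxy)benzaldehyde
Conditions: K2CO3 (1.5 equiv), DMF, rt
Reagents that add atoms: none
Why: Williamson ether synthesis; the phenoxide displaces the primary allylic bromide by SN2 without allylic transposition, so the (E)-geometry of the chain is kept.

**Step 2**
Reactants: 4 2',4',6'-trihydroxyacetophenone (dried azeotropically)
Product: 5 1-[2-hydroxy-4,6-bis(triisopropylsilyloxy)phenyl]ethanone
Conditions: i-Pr3SiCl (2.1 equiv), imidazole (4 equiv), DMF, 0 °C to rt
Reagents that add atoms: triisopropylsilyl chloride, CC(C)[Si](Cl)(C(C)C)C(C)C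
Why: Phenol silylation; the 4-OH and one of the two equivalent ortho hydroxyls react, while the last ortho hydroxyl is held in a hydrogen bond to the acetyl carbonyl and is too hindered for a third bulky silyl group, which leaves free exactly the oxygen that becomes the leaving group.

**Step 3**
Reactants: 5 1-[2-hydroxy-4,6-bis(triisopropylsilyloxy)phenyl]ethanone
Product: 6 2-acetyl-3,5-bis(triisopropylsilyloxy)phenyl trifluoromethanesulfonate
Conditions: Tf2O (1.2 equiv), pyridine (3 equiv), CH2Cl2, 0 °C
Reagents that add atoms: trifluoromethanesulfonic anhydride, O=S(=O)(OS(=O)(=O)C(F)(F)F)C(F)(F)F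
Why: O-Sulfonylation of the chelated phenol turns the oxygen on the future C8a into a leaving group fit for oxidative addition; the silyl ethers and the ketone are inert here.

**Step 4**
Reactants: 6 2-acetyl-3,5-bis(triisopropylsilyloxy)phenyl trifluoromethanesulfonate
Product: 7 3,5-bis(triisopropylsilyloxy)-2-[1-(trimethylsilyloxy)ethenyl]phenyl trifluoromethanesulfonate
Conditions: Me3SiOTf (1.3 equiv), Et3N (2 equiv), CH2Cl2, 0 °C; pentane/cold aq. NaHCO3 work-up, used without chromatography
Reagents that add atoms: trimethylsilyl trifluoromethanesulfonate, C[Si](C)(C)OS(=O)(=O)C(F)(F)F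
Why: Soft enolisation (silyl triflate/amine) of a methyl ketone with a single enolisable position gives the enol silane for the Mukaiyama aldol reaction; the aryl triflate and aryl silyl ethers are untouched.

**Step 5**
Reactants: 7 the trimethylsilyl enol ether; 3 4-(geranyloxy)benzaldehyde
Product: 9 2-{(3S)-3-[4-(geranyloxy)phenyl]-3-hydroxypropanoyl}-3,5-bis(triisopropylsilyloxy)phenyl trifluoromethanesulfonate, via trichlorosilyl aldolate 8 (not isolated)
Conditions: SiCl4 (1.5 equiv), (S,S)-bis-phosphoramide catalyst (two (S)-N,N'-dimethyl-1,1'-binaphthyl-2,2'-diamine phosphoramide units joined through N,N'-dimethylpentane-1,5-diamine, 5 mol %), i-Pr2NEt (10 mol %), CH2Cl2, −78 °C; then cold sat. aq. NaHCO3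
Reagents that add atoms: silicon tetrachloride, Cl[Si](Cl)(Cl)Cl (its SiCl3 group resides in 8 only and is lost on work-up)
Why: Lewis base-activated Mukaiyama aldol addition; the chiral bis-phosphoramide ionises SiCl4 to a cationic chiral silicon Lewis acid that binds the aldehyde, and the enol silane attacks through an open transition state, the (S,S)-catalyst being expected to direct it to the Si face and so set the (S)-carbinol at the future C2, while the low temperature should spare the geranyl ether, silyl ethers and triflate.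

**Step 6**
Reactants: 9 the (S)-β-hydroxy ketone triflate
Product: 10 (2S)-2-[4-(geranyloxy)phenyl]-5,7-bis(triisopropylsilyloxy)-2,3-dihydro-4H-chromen-4-one
Conditions: Pd(OAc)2 (3 mol %), 2-(di-tert-butylphosphino)-1,1'-binaphthyl (4 mol %), Cs2CO3 (1.5 equiv), toluene, 50–65 °C
Reagents that add atoms: none
Why: Zerovalent palladium (formed in situ) inserts into the C8a–OTf bond, which the ortho acyl group activates; carbonate-assisted exchange of triflate for the C2 alkoxide gives a seven-membered aryl(alkoxo)palladium chelate, and C–O reductive elimination forms O1–C8a and returns the catalyst. The closest known reaction type is the palladium-catalysed intramolecular etherification of aryl halides and sulfonates with secondary alcohols that delivers 2-substituted chromans. Ring C closes in a 6-exo mode (O1 attacks C8a, the departing triflate lying outside the new ring) through reductive elimination from the seven-membered palladacycle. No stereocenter is created: the C2–O bond is never broken, so the (S) configuration set by the catalyst in step 5 is retained. The step needs reductive elimination to outrun β-hydride elimination at the palladium alkoxide and base-induced dehydration or retro-aldol cleavage of the β-hydroxy ketone, which the bulky di-tert-butylphosphine ligand, the weak and barely soluble carbonate and the low temperature should secure. Because ring A carries no free phenol, an enone formed by dehydration cannot re-close by oxa-Michael addition, so that side path would cost yield and not enantiomeric purity.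

**Step 7**
Reactants: 10 the bis-silylated (2S)-flavanone
Product: 11 (2S)-5,7-dihydroxy-2-[4-(geranyloxy)phenyl]-2,3-dihydro-4H-chromen-4-one (4'-O-geranylnaringenin)
Conditions: Bu4NF (2.5 equiv), AcOH (2.5 equiv), THF, 0 °C
Reagents that add atoms: none
Why: Fluoride-induced cleavage of aryl silyl ethers (Si–F bond formation); acetic acid protonates the phenoxides as they form, so base-induced opening of ring C and loss of the C2 configuration should not occur, and the geranyl ether and ketone are inert.

**Compound list**
1 | 4-hydroxybenzaldehyde | O=Cc1ccc(O)cc1 | starting material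
2 | geranyl bromide, (2E)-1-bromo-3,7-dimethylocta-2,6-diene | CC(C)=CCC/C(C)=C/CBr | starting material
3 | 4-(geranyloxy)benzaldehyde | CC(C)=CCC/C(C)=C/COc1ccc(C=O)cc1 | intermediate
4 | 2',4',6'-trihydroxyacetophenone | CC(=O)c1c(O)cc(O)cc1O | starting material
5 | 1-[2-hydroxy-4,6-bis(triisopropylsilyloxy)phenyl]ethanone | CC(=O)c1c(O)cc(O[Si](C(C)C)(C(C)C)C(C)C)cc1O[Si](C(C)C)(C(C)C)C(C)C | intermediate
6 | 2-acetyl-3,5-bis(triisopropylsilyloxy)phenyl trifluoromethanesulfonate | CC(=O)c1c(OS(=O)(=O)C(F)(F)F)cc(O[Si](C(C)C)(C(C)C)C(C)C)cc1O[Si](C(C)C)(C(C)C)C(C)C | intermediate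
7 | 3,5-bis(triisopropylsilyloxy)-2-[1-(trimethylsilyloxy)ethenyl]phenyl trifluoromethanesulfonate | C=C(O[Si](C)(C)C)c1c(OS(=O)(=O)C(F)(F)F)cc(O[Si](C(C)C)(C(C)C)C(C)C)cc1O[Si](C(C)C)(C(C)C)C(C)C | intermediate
8 | (S)-O-trichlorosilyl ether of aldol 9 | CC(C)=CCC/C(C)=C/COc1ccc([C@@H](O[Si](Cl)(Cl)Cl)CC(=O)c2c(OS(=O)(=O)C(F)(F)F)cc(O[Si](C(C)C)(C(C)C)C(C)C)cc2O[Si](C(C)C)(C(C)C)C(C)C)cc1 | intermediate (not isolated)
9 | 2-{(3S)-3-[4-(geranyloxy)phenyl]-3-hydroxypropanoyl}-3,5-bis(triisopropylsilyloxy)phenyl trifluoromethanesulfonate | CC(C)=CCC/C(C)=C/COc1ccc([C@@H](O)CC(=O)c2c(OS(=O)(=O)C(F)(F)F)cc(O[Si](C(C)C)(C(C)C)C(C)C)cc2O[Si](C(C)C)(C(C)C)C(C)C)cc1 | intermediate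
10 | (2S)-2-[4-(geranyloxy)phenyl]-5,7-bis(triisopropylsilyloxy)-2,3-dihydro-4H-chromen-4-one | CC(C)=CCC/C(C)=C/COc1ccc([C@@H]2CC(=O)c3c(O[Si](C(C)C)(C(C)C)C(C)C)cc(O[Si](C(C)C)(C(C)C)C(C)C)cc3O2)cc1 | intermediate
11 | (2S)-5,7-dihydroxy-2-[4-(geranyloxy)phenyl]-2,3-dihydro-4H-chromen-4-one | CC(C)=CCC/C(C)=C/COc1ccc([C@@H]2CC(=O)c3c(O)cc(O)cc3O2)cc1 | target

**Step count.** Total: 7 steps. Longest linear sequence: 6 steps (4 to 11, steps 2–7); step 1 is a one-step side branch.

**Steps most likely to fail**

Step 6 (key step). Under carbonate at 50–65 °C the β-hydroxy ketone may dehydrate or fragment by retro-aldol reaction. The palladium alkoxide may undergo β-hydride elimination with reductive loss of the triflate, and zerovalent palladium may ionise the geranyl aryl ether. The closed product may also lose configuration by reversible base-induced opening of ring C. Fallback (from 9, back at 10): the C4 carbonyl is taken to the alcohol level before ring closure. Evans–Tishchenko reduction of 9 (PhCHO, SmI2 cat., THF, −10 °C) should give the anti-1,3-diol 2-O-benzoate F1 with a free C4 hydroxyl. Silylation (Et3SiOTf, 2,6-lutidine) gives the C4 triethylsilyl ether F2, and i-Bu2AlH at −78 °C removes the benzoate to give the C2 alcohol F3. The same palladium-catalysed etherification, now on a substrate with no enolisable ketone, closes ring C to the 4-(triethylsilyloxy)flavan F4. HF·pyridine buffered with pyridine should cleave the alkyl silyl ether in preference to the aryl silyl ethers to give the flavan-4-ol F5, and Dess–Martin periodinane restores the C4 ketone, 10.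

Step 5. The enol silane carries a twisted, doubly ortho-substituted aryl group, so addition may be slow or the facial selectivity insufficient; the cationic silicon Lewis acid may also attack the geranyl alkenes. Fallback (from 6 and 3, back at 9): C–C bond formation and creation of the stereocenter are separated. The lithium enolate of 6 (LiN(SiMe3)2, THF, −78 °C) adds to 3 to give the racemic aldol F6, and Dess–Martin periodinane oxidises it to the 1,3-diketone F7. Asymmetric transfer hydrogenation with RuCl(p-cymene)[(S,S)-TsDPEN] in HCO2H/Et3N should reduce only the unhindered ring B carbonyl, since the ring A carbonyl is flanked by two ortho substituents. By the established sense for aryl ketones it should give the (S)-alcohol 9.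

Step 2. Discrimination among the three hydroxyls may be incomplete, with silylation stopping at the mono-ether or going on to the chelated hydroxyl. Fallback (from 4, back at 6): protection and activation are reordered. One equivalent of i-Pr3SiCl/imidazole silylates only the most acidic, unhindered 4-OH to give the 4-silyl ether F8. One equivalent of Tf2O/pyridine at −20 °C triflates one of the two equivalent ortho hydroxyls to give the monotriflate F9; the other is deactivated by its hydrogen bond to the carbonyl and by the new sulfonate. i-Pr3SiOTf/2,6-lutidine then silylates the remaining hydroxyl to give 6, so that 5 is bypassed.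

**Further compounds**
F1 | step 6 | (1S,3S)-3-[4-(geranyloxy)phenyl]-1-[2-(trifluoromethanesulfonyloxy)-4,6-bis(triisopropylsilyloxy)phenyl]propane-1,3-diol 3-benzoate (anti) | CC(C)=CCC/C(C)=C/COc1ccc([C@@H](OC(=O)c2ccccc2)C[C@H](O)c2c(OS(=O)(=O)C(F)(F)F)cc(O[Si](C(C)C)(C(C)C)C(C)C)cc2O[Si](C(C)C)(C(C)C)C(C)C)cc1
F2 | step 6 | 1-O-triethylsilyl ether of F1 | CC(C)=CCC/C(C)=C/COc1ccc([C@@H](OC(=O)c2ccccc2)C[C@H](O[Si](CC)(CC)CC)c2c(OS(=O)(=O)C(F)(F)F)cc(O[Si](C(C)C)(C(C)C)C(C)C)cc2O[Si](C(C)C)(C(C)C)C(C)C)cc1
F3 | step 6 | 2-{(1S,3S)-3-[4-(geranyloxy)phenyl]-3-hydroxy-1-(triethylsilyloxy)propyl}-3,5-bis(triisopropylsilyloxy)phenyl trifluoromethanesulfonate | CC(C)=CCC/C(C)=C/COc1ccc([C@@H](O)C[C@H](O[Si](CC)(CC)CC)c2c(OS(=O)(=O)C(F)(F)F)cc(O[Si](C(C)C)(C(C)C)C(C)C)cc2O[Si](C(C)C)(C(C)C)C(C)C)cc1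
F4 | step 6 | (2S,4S)-2-[4-(geranyloxy)phenyl]-4-(triethylsilyloxy)-5,7-bis(triisopropylsilyloxy)chromane | CC(C)=CCC/C(C)=C/COc1ccc([C@@H]2C[C@H](O[Si](CC)(CC)CC)c3c(O[Si](C(C)C)(C(C)C)C(C)C)cc(O[Si](C(C)C)(C(C)C)C(C)C)cc3O2)cc1
F5 | step 6 | (2S,4S)-2-[4-(geranyloxy)phenyl]-5,7-bis(triisopropylsilyloxy)chroman-4-ol | CC(C)=CCC/C(C)=C/COc1ccc([C@@H]2C[C@H](O)c3c(O[Si](C(C)C)(C(C)C)C(C)C)cc(O[Si](C(C)C)(C(C)C)C(C)C)cc3O2)cc1
F6 | step 5 | racemic 2-{3-[4-(geranyloxy)phenyl]-3-hydroxypropanoyl}-3,5-bis(triisopropylsilyloxy)phenyl trifluoromethanesulfonate | CC(C)=CCC/C(C)=C/COc1ccc(C(O)CC(=O)c2c(OS(=O)(=O)C(F)(F)F)cc(O[Si](C(C)C)(C(C)C)C(C)C)cc2O[Si](C(C)C)(C(C)C)C(C)C)cc1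
F7 | step 5 | 2-{3-[4-(geranyloxy)phenyl]-3-oxopropanoyl}-3,5-bis(triisopropylsilyloxy)phenyl trifluoromethanesulfonate | CC(C)=CCC/C(C)=C/COc1ccc(C(=O)CC(=O)c2c(OS(=O)(=O)C(F)(F)F)cc(O[Si](C(C)C)(C(C)C)C(C)C)cc2O[Si](C(C)C)(C(C)C)C(C)C)cc1
F8 | step 2 | 1-[2,6-dihydroxy-4-(triisopropylsilyloxy)phenyl]ethanone | CC(=O)c1c(O)cc(O[Si](C(C)C)(C(C)C)C(C)C)cc1O
F9 | step 2 | 2-acetyl-3-hydroxy-5-(triisopropylsilyloxy)phenyl trifluoromethanesulfonate | CC(=O)c1c(O)cc(O[Si](C(C)C)(C(C)C)C(C)C)cc1OS(=O)(=O)C(F)(F)F
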